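The flavone pyranone ring (O1, C2, C3, C4) is fused to a phloroglucinol-type ring A whose C8 carries ring B of the flavanone half. O1 is a phenol oxygen, C4 is one carbonyl carbon and C3–C2 is an aryl-capped two-carbon unit, so this ring can be grown from iodophenol, CO and 4-ethynylanisole once the crowded C8–C3' biaryl bond exists.
Target ⇒ BCl3 cleavage of two benzyl ethers and the peri 5-OMe ⇒ flavanone C2–C1' bond by enantioselective palladium-catalysed addition of the flavone-bearing arylboronic acid to 5-benzyloxy-7-methoxychromone. This sets 2S two steps from the end, after all basic steps.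
Boronic acid ⇒ aryl bromide ⇒ three-component carbonylative annulation (C4a–C4, C4–C3, O1–C2) of a 2-aryl-6-iodo-3,5-dimethoxyphenol.
Iodophenol ⇒ two electrophilic iodinations and one iodide-selective Suzuki coupling on symmetric 3,5-dimethoxyphenol. The boronic acid partner comes from 4-bromophenol, and no alkyllithium ever meets the aryl bromide.
Ring order: the four benzene rings are bought. The flavone pyranone ring closes in step 7. The pyranone ring of the flavanone half closes as a chromone in step 12 (side branch) and is saturated at C2–C3 in step 13.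

Key step: step 7

Assumption 1: the facial sense of the t-BuPyOx–palladium catalyst on chromones is taken to parallel that on 3-substituted cyclohexenones, which points to the (R)-ligand for Re-face attack at C2 (2S). If the CD curve of 23 says otherwise, the (S)-ligand is used and nothing else changes.
Assumption 2: the target string defines no axial chirality, so the C8–C3' axis is treated as rotationally labile and only C2 is controlled.

Step 1
Reactants: 1 4-bromophenol
Product: 2 4-bromo-2-iodophenol
Conditions: NIS (1.0 equiv), TsOH·H2O (10 mol %), MeCN, rt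
Reagents that add atoms: N-iodosuccinimide, O=C1CCC(=O)N1I
Why: Electrophilic aromatic iodination, in which bromine blocks the para position so that acid-activated NIS can only attack ortho to the hydroxyl and one equivalent stops at the mono-iodide.

Step 2
Reactants: 2 4-bromo-2-iodophenol
Product: 3 1-(benzyloxy)-4-bromo-2-iodobenzene
Conditions: BnBr, K2CO3, DMF, rt
Reagents that add atoms: benzyl bromide, BrCc1ccccc1
Why: Williamson ether synthesis on the phenoxide, to which both aryl halides are inert.

Step 3
Reactants: 3 1-(benzyloxy)-4-bromo-2-iodobenzene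
Product: 6 [2-(benzyloxy)-5-bromophenyl]boronic acid, via arylmagnesium chloride 4 (not isolated), via dimethyl arylboronate 5 (not isolated)
Conditions: i-PrMgCl, THF, −30 °C; B(OMe)3, −30 °C to rt; aq HCl
Reagents that add atoms: isopropylmagnesium chloride, CC(C)[Mg]Cl (Mg and Cl stand only in 4); trimethyl borate, COB(OC)OC; water, O
Why: Iodine–magnesium exchange is far faster than bromine–magnesium exchange and is helped by the ortho alkoxy group, so the Grignard reagent forms only at the former C–I carbon and is trapped by the borate (electrophilic borylation, then hydrolysis).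

Step 4
Reactants: 7 3,5-dimethoxyphenol
Product: 8 2-iodo-3,5-dimethoxyphenol
Conditions: NIS (1.0 equiv), MeCN, −20 to 0 °C, dark
Reagents that add atoms: N-iodosuccinimide, O=C1CCC(=O)N1I
Why: Electrophilic aromatic iodination of a symmetric phenol, whose two equivalent carbons ortho to OH are less crowded than the carbon between the two methoxy groups, so the minor para isomer should be removable by chromatography.

Step 5
Reactants: 8 2-iodo-3,5-dimethoxyphenol (1.15 equiv); 6 [2-(benzyloxy)-5-bromophenyl]boronic acid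
Product: 9 2-[2-(benzyloxy)-5-bromophenyl]-3,5-dimethoxyphenol
Conditions: Pd(PPh3)4 (5 mol %), aq Na2CO3, DME, 80 °C
Reagents that add atoms: none
Why: Suzuki–Miyaura coupling, in which zerovalent palladium bearing PPh3 inserts into the C–I bond of 8 much faster than into the alkoxy-deactivated C–Br bond of 6 or 9, and the slight excess of 8 keeps an iodide available to the catalyst so that the bromine is carried through.

Step 6
Reactants: 9 2-[2-(benzyloxy)-5-bromophenyl]-3,5-dimethoxyphenol
Product: 10 2-[2-(benzyloxy)-5-bromophenyl]-6-iodo-3,5-dimethoxyphenol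
Conditions: NIS (1.0 equiv), CH2Cl2, −20 to 0 °C, dark
Reagents that add atoms: N-iodosuccinimide, O=C1CCC(=O)N1I
Why: Electrophilic aromatic iodination, in which C6 lies between OH and one OMe whereas C4 is walled in by two OMe groups (one pushed toward it by the new aryl group), the same steric bias that sends halogen to C8 rather than C6 of 5,7-dialkoxyflavans and 5,7-dialkoxyflavones, and the bromoaryl ring is too electron-poor to compete.

Step 7
Reactants: 10 2-[2-(benzyloxy)-5-bromophenyl]-6-iodo-3,5-dimethoxyphenol; 11 4-ethynylanisole (1.5 equiv); 12 carbon monoxide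
Product: 15 8-[2-(benzyloxy)-5-bromophenyl]-5,7-dimethoxy-2-(4-methoxyphenyl)-4H-chromen-4-one, via ortho-hydroxyaryl ynone 13 (not isolated), via diethylamino enaminone 14 (not isolated)
Conditions: PdCl2(PPh3)2 (5 mol %), CO (10 bar), Et2NH, 70 °C
Reagents that add atoms: diethylamine, CCNCC (its atoms stand only in 14 and leave again on ring closure)
Why: PdCl2(PPh3)2 is reduced in the amine to zerovalent palladium, which inserts into the C–I bond of 10; CO then migrates in to give an aroyl complex of divalent palladium, and amine-assisted transfer of the alkynyl group of 11 followed by reductive elimination forges C4a–C4 and C4–C3 in ynone 13. Diethylamine adds to the β-carbon of the ynone to give enaminone 14, and the neighbouring phenol oxygen attacks that same carbon and expels the amine, which makes O1–C2 and closes the pyranone in a 6-endo addition–elimination. The closest known reaction type is the carbonylative Sonogashira annulation of 2-iodophenols with terminal alkynes to flavones in a secondary amine. No stereocentre is formed. Flavone must win over aurone, and the 5-exo attack on the alkyne carbon next to the carbonyl is shut off once the triple bond has become the enaminone, whose only electrophilic carbon is C2. C–I must react before C–Br, which holds because the iodide adds far faster and CO-ligated zerovalent palladium with PPh3 is too electron-poor to engage an alkoxy-substituted aryl bromide at 70 °C, while the CO pressure also holds back the CO-free alkynylation that would lead to a benzofuran.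

Step 8
Reactants: 15 8-[2-(benzyloxy)-5-bromophenyl]-5,7-dimethoxy-2-(4-methoxyphenyl)-4H-chromen-4-one
Product: 16 8-[2-(benzyloxy)-5-(4,4,5,5-tetramethyl-1,3,2-dioxaborolan-2-yl)phenyl]-5,7-dimethoxy-2-(4-methoxyphenyl)-4H-chromen-4-one
Conditions: B2pin2, PdCl2(dppf) (5 mol %), KOAc, 1,4-dioxane, 90 °C
Reagents that add atoms: bis(pinacolato)diboron, CC1(C)OB(OC1(C)C)B1OC(C)(C)C(C)(C)O1
Why: Miyaura borylation of the unhindered C–Br bond para to the benzyloxy group, with KOAc too weak a base to start Suzuki homocoupling or to harm the flavone.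

Step 9
Reactants: 16 pinacol boronate
Product: 17 {4-(benzyloxy)-3-[5,7-dimethoxy-2-(4-methoxyphenyl)-4-oxo-4H-chromen-8-yl]phenyl}boronic acid
Conditions: NaIO4, NH4OAc, acetone–THF–H2O, rt
Reagents that add atoms: water, O
Why: Periodate-driven hydrolysis of the pinacol ester, in which glycol cleavage of the liberated pinacol pulls the equilibrium to the free boronic acid needed in step 13, and the substrate has no free phenol or diol for periodate to oxidise.

Step 10
Reactants: 18 2,4,6-trihydroxyacetophenone
Product: 19 2,6-dihydroxy-4-methoxyacetophenone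
Conditions: Me2SO4 (1.0 equiv), K2CO3 (1.0 equiv), acetone, reflux
Reagents that add atoms: dimethyl sulfate, COS(=O)(=O)OC
Why: Williamson-type O-methylation, in which the 4-OH is the only hydroxyl that cannot hydrogen-bond to the carbonyl and is the most acidic, so one equivalent of base and dimethyl sulfate alkylates it first.

Step 11
Reactants: 19 2,6-dihydroxy-4-methoxyacetophenone
Product: 20 2-(benzyloxy)-6-hydroxy-4-methoxyacetophenone
Conditions: BnBr (1.05 equiv), K2CO3, acetone, reflux
Reagents that add atoms: benzyl bromide, BrCc1ccccc1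
Why: Williamson ether synthesis on two equivalent hydroxyls, after which the last one is locked in a strong hydrogen bond to the ketone and stays free for the ring closure.

Step 12
Reactants: 20 2-(benzyloxy)-6-hydroxy-4-methoxyacetophenone
Product: 22 5-(benzyloxy)-7-methoxy-4H-chromen-4-one, via dimethylamino enaminone 21 (not isolated)
Conditions: Me2NCH(OMe)2, toluene, 100 °C; evaporate; aq HCl, CH2Cl2, 40 °C
Reagents that add atoms: N,N-dimethylformamide dimethyl acetal, COC(OC)N(C)C
Why: Enaminone route to chromones, in which the amide acetal condenses with the acetyl CH3 and acid then lets the ortho phenol add to the β-carbon and expel dimethylamine in a 6-endo addition–elimination that an aryl benzyl ether tolerates.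

Step 13
Reactants: 17 flavone-bearing arylboronic acid; 22 5-(benzyloxy)-7-methoxy-4H-chromen-4-one (2 equiv)
Product: 23 (2S)-5-(benzyloxy)-2-{4-(benzyloxy)-3-[5,7-dimethoxy-2-(4-methoxyphenyl)-4-oxo-4H-chromen-8-yl]phenyl}-7-methoxy-2,3-dihydro-4H-chromen-4-one
Conditions: Pd(OCOCF3)2 (10 mol %), (R)-4-tert-butyl-2-(pyridin-2-yl)-4,5-dihydrooxazole [(R)-t-BuPyOx, 12 mol %], NH4PF6 (30 mol %), H2O (5 equiv), ClCH2CH2Cl, 60 °C
Reagents that add atoms: none
Why: Palladium-catalysed asymmetric conjugate addition of an arylboronic acid (the palladium counterpart of the Hayashi–Miyaura reaction), in which transmetalation gives a cationic aryl complex of divalent palladium, the chromone C2=C3 bond inserts with the ligand tert-butyl group blocking one face so that the aryl group reaches the Re face of C2 (2S), water protonates the palladium enolate, and the 2-aryl-substituted enone of the flavone half is too hindered to compete.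

Step 14
Reactants: 23 protected (2S)-dihydrobiflavone
Product: 24 target with 2S configuration
Conditions: BCl3 (10 equiv), C6HMe5 (6 equiv), CH2Cl2, −78 °C, then 0 °C; MeOH quench at −78 °C, neutral aqueous work-up
Reagents that add atoms: none
Why: Lewis-acid ether cleavage, in which BCl3 with pentamethylbenzene as benzyl-cation trap removes both aryl benzyl ethers at −78 °C and, on warming to 0 °C, the boron chelate between the flavone C4 carbonyl and the peri 5-OMe delivers chloride to that methyl only, while the three non-chelated methyl ethers resist BCl3 and the cold, base-free medium should leave the 2S centre untouched.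

Compound list
1 | 4-bromophenol | Oc1ccc(Br)cc1 | starting material
2 | 4-bromo-2-iodophenol | Oc1ccc(Br)cc1I | intermediate
3 | 1-(benzyloxy)-4-bromo-2-iodobenzene | Brc1ccc(OCc2ccccc2)c(I)c1 | intermediate
4 | [2-(benzyloxy)-5-bromophenyl]magnesium chloride, formed in the flask | Cl[Mg]c1cc(Br)ccc1OCc1ccccc1 | intermediate
5 | dimethyl [2-(benzyloxy)-5-bromophenyl]boronate, formed in the flask | COB(OC)c1cc(Br)ccc1OCc1ccccc1 | intermediate
6 | [2-(benzyloxy)-5-bromophenyl]boronic acid | OB(O)c1cc(Br)ccc1OCc1ccccc1 | intermediate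
7 | 3,5-dimethoxyphenol | COc1cc(O)cc(OC)c1 | starting material
8 | 2-iodo-3,5-dimethoxyphenol | COc1cc(O)c(I)c(OC)c1 | intermediate
9 | 2-[2-(benzyloxy)-5-bromophenyl]-3,5-dimethoxyphenol | COc1cc(O)c(-c2cc(Br)ccc2OCc2ccccc2)c(OC)c1 | intermediate
10 | 2-[2-(benzyloxy)-5-bromophenyl]-6-iodo-3,5-dimethoxyphenol | COc1cc(OC)c(I)c(O)c1-c1cc(Br)ccc1OCc1ccccc1 | intermediate
11 | 4-ethynylanisole | C#Cc1ccc(OC)cc1 | starting material
12 | carbon monoxide | [C-]#[O+] | starting material
13 | 1-{3-[2-(benzyloxy)-5-bromophenyl]-2-hydroxy-4,6-dimethoxyphenyl}-3-(4-methoxyphenyl)prop-2-yn-1-one, formed in the flask | COc1ccc(C#CC(=O)c2c(OC)cc(OC)c(-c3cc(Br)ccc3OCc3ccccc3)c2O)cc1 | intermediate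
14 | 1-{3-[2-(benzyloxy)-5-bromophenyl]-2-hydroxy-4,6-dimethoxyphenyl}-3-(diethylamino)-3-(4-methoxyphenyl)prop-2-en-1-one, alkene geometry not fixed, formed in the flask | CCN(CC)C(=CC(=O)c1c(OC)cc(OC)c(-c2cc(Br)ccc2OCc2ccccc2)c1O)c1ccc(OC)cc1 | intermediate
15 | 8-[2-(benzyloxy)-5-bromophenyl]-5,7-dimethoxy-2-(4-methoxyphenyl)-4H-chromen-4-one (8-(2-benzyloxy-5-bromophenyl)-5,7,4'-trimethoxyflavone) | COc1ccc(-c2cc(=O)c3c(OC)cc(OC)c(-c4cc(Br)ccc4OCc4ccccc4)c3o2)cc1 | intermediate
16 | 8-[2-(benzyloxy)-5-(4,4,5,5-tetramethyl-1,3,2-dioxaborolan-2-yl)phenyl]-5,7-dimethoxy-2-(4-methoxyphenyl)-4H-chromen-4-one | COc1ccc(-c2cc(=O)c3c(OC)cc(OC)c(-c4cc(B5OC(C)(C)C(C)(C)O5)ccc4OCc4ccccc4)c3o2)cc1 | intermediate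
17 | {4-(benzyloxy)-3-[5,7-dimethoxy-2-(4-methoxyphenyl)-4-oxo-4H-chromen-8-yl]phenyl}boronic acid | COc1ccc(-c2cc(=O)c3c(OC)cc(OC)c(-c4cc(B(O)O)ccc4OCc4ccccc4)c3o2)cc1 | intermediate
18 | 2,4,6-trihydroxyacetophenone (phloroacetophenone) | CC(=O)c1c(O)cc(O)cc1O | starting material
19 | 2,6-dihydroxy-4-methoxyacetophenone | CC(=O)c1c(O)cc(OC)cc1O | intermediate
20 | 2-(benzyloxy)-6-hydroxy-4-methoxyacetophenone | CC(=O)c1c(O)cc(OC)cc1OCc1ccccc1 | intermediate
21 | (E)-1-[2-(benzyloxy)-6-hydroxy-4-methoxyphenyl]-3-(dimethylamino)prop-2-en-1-one, formed in the flask | CN(C)/C=C/C(=O)c1c(O)cc(OC)cc1OCc1ccccc1 | intermediate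
22 | 5-(benzyloxy)-7-methoxy-4H-chromen-4-one | COc1cc(OCc2ccccc2)c2c(=O)ccoc2c1 | intermediate
23 | (2S)-5-(benzyloxy)-2-{4-(benzyloxy)-3-[5,7-dimethoxy-2-(4-methoxyphenyl)-4-oxo-4H-chromen-8-yl]phenyl}-7-methoxy-2,3-dihydro-4H-chromen-4-one | COc1ccc(-c2cc(=O)c3c(OC)cc(OC)c(-c4cc([C@@H]5CC(=O)c6c(OCc7ccccc7)cc(OC)cc6O5)ccc4OCc4ccccc4)c3o2)cc1 | intermediate
24 | target | COc1ccc(-c2cc(=O)c3c(O)cc(OC)c(-c4cc([C@@H]5CC(=O)c6c(O)cc(OC)cc6O5)ccc4O)c3o2)cc1 | target

Total step count: 14.
Longest linear sequence: 10 (steps 1, 2, 3, 5, 6, 7, 8, 9, 13, 14).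

Steps most likely to fail

Step 7.
- What may go wrong: diethylamine may capture the aroylpalladium intermediate (aminocarbonylation). CO-free alkynylation may be followed by benzofuran closure. Oxidative addition at the doubly flanked, electron-rich C–I bond may be sluggish enough to erode the iodide-over-bromide discrimination.
- Fallback: it sets out from 10 and 11 and comes back at 13, and so at 15. The C4 carbon is brought in as part of a preformed acyl donor instead of CO.
- Compound 11 is deprotonated (n-BuLi, THF, −78 °C) to lithium (4-methoxyphenyl)acetylide F1. This is acylated with N-methoxy-N-methylcarbamoyl chloride to give N-methoxy-N-methyl-3-(4-methoxyphenyl)prop-2-ynamide F2.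
- Compound 10 is turned into its magnesium phenoxide with MeMgCl and LiCl (THF, −20 °C). Iodine–magnesium exchange with i-PrMgCl leaves the bromide alone and gives the doubly magnesiated phenoxide F3.
- Addition of F3 to the Weinreb amide F2 and mild acidic work-up gives ynone 13, now isolated. Warming 13 with Et2NH in EtOH closes it through 14 to 15.

Step 13.
- What may go wrong: insertion into the electron-rich 5,7-dialkoxychromone may be slow, with protodeboronation taking over. Facial selectivity may be poor with a para-alkoxy arylboronic acid.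
- Fallback: it sets out from 15 and 20 and comes back at 23. The flavanone is built through a chalcone and resolved by reduction.
- Reductive carbonylation of 15 (Pd(OAc)2, P(1-Ad)2(n-Bu), CO/H2, TMEDA, toluene, 100 °C) gives 4-(benzyloxy)-3-[5,7-dimethoxy-2-(4-methoxyphenyl)-4-oxo-4H-chromen-8-yl]benzaldehyde F4.
- Claisen–Schmidt condensation of F4 with 20 (KOH, EtOH, rt) gives the (E)-2'-hydroxychalcone F5.
- Oxa-Michael closure of F5 (NaOAc, EtOH, reflux) gives the racemic protected flavanone F6.
- Kinetic resolution of F6 follows by Noyori–Ikariya transfer hydrogenation (RuCl(p-cymene)[(R,R)-TsDPEN], HCO2H/Et3N, EtOAc, rt, run to about half conversion). By the usual sense of this catalyst family it should consume the 2R ketone as the 2,4-cis (2R,4R)-flavan-4-ol F7. The 2S ketone 23 stays behind and is separated by chromatography.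

Step 14.
- What may go wrong: Lewis-acid-induced reversible opening of the flavanone ring may erode the C2 configuration. The non-chelated methyl ethers may be attacked while the slower peri demethylation is driven to completion.
- Fallback: it sets out from 15 and comes back at 24. The BCl3 chemistry is moved ahead of the stereocentre and the route ends with a neutral hydrogenolysis.
- Compound 15 with BCl3 and C6HMe5 (CH2Cl2, −78 to 0 °C) gives 8-(5-bromo-2-hydroxyphenyl)-5-hydroxy-7-methoxy-2-(4-methoxyphenyl)-4H-chromen-4-one F8.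
- Benzylation of F8 (BnBr, K2CO3, DMF, 70 °C) gives the bis(benzyl ether) F9.
- The conditions of steps 8, 9 and 13 then lead through the pinacol boronate F10 and the boronic acid F11 to the (2S)-tris(benzyl ether) F12.
- Hydrogenolysis of F12 (H2 at 1 atm, Pd/C, EtOAc–THF, rt) removes all three benzyl groups and should leave the flavone double bond, both carbonyls and C2 untouched, which gives 24.

Further compounds
F1 | step 7 | lithium (4-methoxyphenyl)acetylide | [Li]C#Cc1ccc(OC)cc1
F2 | step 7 | N-methoxy-N-methyl-3-(4-methoxyphenyl)prop-2-ynamide | CON(C)C(=O)C#Cc1ccc(OC)cc1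
F3 | step 7 | chloromagnesium 2-[2-(benzyloxy)-5-bromophenyl]-6-(chloromagnesio)-3,5-dimethoxyphenoxide | COc1cc(OC)c([Mg]Cl)c(O[Mg]Cl)c1-c1cc(Br)ccc1OCc1ccccc1
F4 | step 13 | 4-(benzyloxy)-3-[5,7-dimethoxy-2-(4-methoxyphenyl)-4-oxo-4H-chromen-8-yl]benzaldehyde | COc1ccc(-c2cc(=O)c3c(OC)cc(OC)c(-c4cc(C=O)ccc4OCc4ccccc4)c3o2)cc1
F5 | step 13 | (E)-1-[2-(benzyloxy)-6-hydroxy-4-methoxyphenyl]-3-{4-(benzyloxy)-3-[5,7-dimethoxy-2-(4-methoxyphenyl)-4-oxo-4H-chromen-8-yl]phenyl}prop-2-en-1-one | COc1ccc(-c2cc(=O)c3c(OC)cc(OC)c(-c4cc(/C=C/C(=O)c5c(O)cc(OC)cc5OCc5ccccc5)ccc4OCc4ccccc4)c3o2)cc1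
F6 | step 13 | racemic 5-(benzyloxy)-2-{4-(benzyloxy)-3-[5,7-dimethoxy-2-(4-methoxyphenyl)-4-oxo-4H-chromen-8-yl]phenyl}-7-methoxy-2,3-dihydro-4H-chromen-4-one | COc1ccc(-c2cc(=O)c3c(OC)cc(OC)c(-c4cc(C5CC(=O)c6c(OCc7ccccc7)cc(OC)cc6O5)ccc4OCc4ccccc4)c3o2)cc1
F7 | step 13 | 8-{2-(benzyloxy)-5-[(2R,4R)-5-(benzyloxy)-4-hydroxy-7-methoxy-3,4-dihydro-2H-chromen-2-yl]phenyl}-5,7-dimethoxy-2-(4-methoxyphenyl)-4H-chromen-4-one | COc1ccc(-c2cc(=O)c3c(OC)cc(OC)c(-c4cc([C@H]5C[C@@H](O)c6c(OCc7ccccc7)cc(OC)cc6O5)ccc4OCc4ccccc4)c3o2)cc1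
F8 | step 14 | 8-(5-bromo-2-hydroxyphenyl)-5-hydroxy-7-methoxy-2-(4-methoxyphenyl)-4H-chromen-4-one | COc1ccc(-c2cc(=O)c3c(O)cc(OC)c(-c4cc(Br)ccc4O)c3o2)cc1
F9 | step 14 | 5-(benzyloxy)-8-[2-(benzyloxy)-5-bromophenyl]-7-methoxy-2-(4-methoxyphenyl)-4H-chromen-4-one | COc1ccc(-c2cc(=O)c3c(OCc4ccccc4)cc(OC)c(-c4cc(Br)ccc4OCc4ccccc4)c3o2)cc1
F10 | step 14 | 5-(benzyloxy)-8-[2-(benzyloxy)-5-(4,4,5,5-tetramethyl-1,3,2-dioxaborolan-2-yl)phenyl]-7-methoxy-2-(4-methoxyphenyl)-4H-chromen-4-one | COc1ccc(-c2cc(=O)c3c(OCc4ccccc4)cc(OC)c(-c4cc(B5OC(C)(C)C(C)(C)O5)ccc4OCc4ccccc4)c3o2)cc1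
F11 | step 14 | {4-(benzyloxy)-3-[5-(benzyloxy)-7-methoxy-2-(4-methoxyphenyl)-4-oxo-4H-chromen-8-yl]phenyl}boronic acid | COc1ccc(-c2cc(=O)c3c(OCc4ccccc4)cc(OC)c(-c4cc(B(O)O)ccc4OCc4ccccc4)c3o2)cc1
F12 | step 14 | (2S)-5-(benzyloxy)-2-{4-(benzyloxy)-3-[5-(benzyloxy)-7-methoxy-2-(4-methoxyphenyl)-4-oxo-4H-chromen-8-yl]phenyl}-7-methoxy-2,3-dihydro-4H-chromen-4-one | COc1ccc(-c2cc(=O)c3c(OCc4ccccc4)cc(OC)c(-c4cc([C@@H]5CC(=O)c6c(OCc7ccccc7)cc(OC)cc6O5)ccc4OCc4ccccc4)c3o2)cc1
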